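## Retrosynthetic overview

1. Tauranin 17 ⇐ methoxyquinone 16 (OMe → OH) ⇐ benzylic alcohol 15 (oxidative demethylation) ⇐ aldehyde 14 (reduction); the quinone is unmasked last.
2. 14 ⇐ acyclic trienyl arene 12 by one enantioselective, proton-initiated bicyclisation: ring A closes first (C4–C5), then ring B (C9–C10). The β,γ-unsaturated tert-butyl ester terminates the cascade as a spiro-β-lactone that loses CO2 to leave the C8 exo-methylene.
3. 12 ⇐ Z-selective 1,6-addition of the aryl Grignard made from acetal 8 (from 2,3,5-trimethoxybenzaldehyde 7) to 3-vinyl dienoate 6.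
4. 6 ⇐ (E)-enol triflate 4 + vinylboronate 5; 4 ⇐ β-keto ester 3 ⇐ geranyl bromide 1 + tert-butyl acetoacetate 2.

Assumption: 2,3,5-trimethoxybenzaldehyde (7) is taken as a catalogue compound, and enolate/alkoxide salts that are merely protonated on work-up are not numbered separately.

## Route

Step 1
Reactants: 1 geranyl bromide [(2E)-1-bromo-3,7-dimethylocta-2,6-diene]; 2 tert-butyl acetoacetate
Product: 3 tert-butyl (6E)-7,11-dimethyl-3-oxododeca-6,10-dienoate
Conditions: 2, NaH, THF, 0 °C; n-BuLi, 0 °C; then 1, 0 °C → rt; cold 1 M HCl quench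
Reagents that add atoms: none
Why: Acetoacetate dianion γ-alkylation (Weiler type): the more basic terminal carbanion displaces the primary allylic bromide by SN2, so the E-alkene of the geranyl unit is carried over unchanged.

Step 2
Reactants: 3 tert-butyl (6E)-7,11-dimethyl-3-oxododeca-6,10-dienoate
Product: 4 tert-butyl (2E,6E)-7,11-dimethyl-3-(trifluoromethanesulfonyloxy)dodeca-2,6,10-trienoate
Conditions: Tf2O, aq. Me4NOH, hexanes, 5 °C
Reagents that add atoms: trifluoromethanesulfonic anhydride, O=S(=O)(OS(=O)(=O)C(F)(F)F)C(F)(F)F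
Why: Stereoselective enol triflation: the non-chelated (extended) tetramethylammonium enolate is O-sulfonylated to the (E)-enol triflate (OTf trans to the ester), and the isolated alkenes are inert.

Step 3
Reactants: 4 tert-butyl (2E,6E)-7,11-dimethyl-3-(trifluoromethanesulfonyloxy)dodeca-2,6,10-trienoate; 5 vinylboronic acid pinacol ester (2-ethenyl-4,4,5,5-tetramethyl-1,3,2-dioxaborolane)
Product: 6 tert-butyl (2E,6E)-3-ethenyl-7,11-dimethyldodeca-2,6,10-trienoate
Conditions: Pd(PPh3)4 (3 mol %), K3PO4, dioxane/H2O, 50 °C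
Reagents that add atoms: none
Why: Suzuki–Miyaura coupling of the enol triflate proceeds with retention, placing the vinyl group trans to the ester so that the diene can adopt the s-cis conformation needed in step 5.

Step 4
Reactants: 7 2,3,5-trimethoxybenzaldehyde
Product: 8 1-(dimethoxymethyl)-2,3,5-trimethoxybenzene
Conditions: HC(OMe)3, p-TsOH (1 mol %), CH2Cl2, rt; Et3N quench
Reagents that add atoms: trimethyl orthoformate, COC(OC)OC
Why: Acid-catalysed acetalisation masks the aldehyde as a weakly coordinating dimethyl acetal for the organometallic step.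

Step 5
Reactants: 8 1-(dimethoxymethyl)-2,3,5-trimethoxybenzene; 6 tert-butyl (2E,6E)-3-ethenyl-7,11-dimethyldodeca-2,6,10-trienoate
Product: 12 tert-butyl (3Z)-3-[(3E)-4,8-dimethylnona-3,7-dien-1-yl]-5-(4-formyl-2,3,6-trimethoxyphenyl)pent-3-enoate, via aryllithium 9 (not isolated), via aryl Grignard 10 (not isolated), via acetal ester 11 (not isolated)
Conditions: 8, n-BuLi, THF, 0 °C; MgBr2·OEt2, 0 °C; then 6, FeCl2 (5 mol %), THF, −40 → 0 °C; 1 M HCl/THF, rt
Reagents that add atoms: water, O
Why: Directed ortho-lithiation at C4 (the only position flanked by two OMe groups), Li→Mg transmetalation and iron-catalysed 1,6-conjugate addition through an η4-s-cis-diene iron complex deliver the aryl group to the terminal carbon and fix CH2Ar cis to CH2CO2tBu (3Z) after kinetic α-protonation of the dienolate; the acidic work-up hydrolyses the acetal.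

Step 6
Reactants: 12 tert-butyl (3Z)-3-[(3E)-4,8-dimethylnona-3,7-dien-1-yl]-5-(4-formyl-2,3,6-trimethoxyphenyl)pent-3-enoate
Product: 14 2,3,5-trimethoxy-4-{[(1S,4aS,8aS)-5,5,8a-trimethyl-2-methylidenedecahydronaphthalen-1-yl]methyl}benzaldehyde, via spiro-β-lactone 13 (not isolated)
Conditions: confined chiral IDPi Brønsted acid (5 mol %; the enantiomer that gives (−)-ambrox from (3E,7E)-homofarnesol), (CF3)3COH/CH2Cl2, 0.02 M, −20 °C; then Et3N; PhMe, 120 °C
Reagents that add atoms: none
Why: Proposed new method: the confined chiral acid protonates the terminal prenyl alkene of the chair–chair folded polyene inside its ion pair (closest known reaction: IDPi-catalysed bicyclisation of homofarnesol to ambrox), anti additions across the 7E and 3Z alkenes set C5, C10 and C9 in one event (CH2Ar ends equatorial because it is trans to C7 on the alkene), and the C8 cation is captured 4-exo by the tert-butyl ester carbonyl with loss of isobutene (cf. halo-β-lactonisation of β,γ-unsaturated acids) to give spiro-β-lactone 13, whose thermal [2+2] cycloreversion after base quench extrudes CO2 and can only place the alkene at C8=C12; the CH2CO2tBu group also makes the 8,9-alkene less nucleophilic than the prenyl terminus, which an allylsilane terminator would not be under Brønsted acid.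

Step 7
Reactants: 14 2,3,5-trimethoxy-4-{[(1S,4aS,8aS)-5,5,8a-trimethyl-2-methylidenedecahydronaphthalen-1-yl]methyl}benzaldehyde
Product: 15 [2,3,5-trimethoxy-4-{[(1S,4aS,8aS)-5,5,8a-trimethyl-2-methylidenedecahydronaphthalen-1-yl]methyl}phenyl]methanol
Conditions: NaBH4, MeOH/THF, 0 °C
Reagents that add atoms: none
Why: Borohydride 1,2-reduction of the aryl aldehyde; the 1,1-disubstituted alkene, the aryl ethers and the stereocentres are untouched.

Step 8
Reactants: 15 [2,3,5-trimethoxy-4-{[(1S,4aS,8aS)-5,5,8a-trimethyl-2-methylidenedecahydronaphthalen-1-yl]methyl}phenyl]methanol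
Product: 16 5-(hydroxymethyl)-3-methoxy-2-{[(1S,4aS,8aS)-5,5,8a-trimethyl-2-methylidenedecahydronaphthalen-1-yl]methyl}cyclohexa-2,5-diene-1,4-dione
Conditions: (NH4)2Ce(NO3)6 (2.2 equiv), MeCN/H2O, 0 °C, 15 min
Reagents that add atoms: water, O
Why: CAN oxidative demethylation (arene radical cation, water attack at the para-related C2 and C5 methoxy carbons) gives the p-quinone and leaves the C3 methoxy as a vinylogous ester; the exocyclic alkene and primary alcohol survive the short, cold reaction.

Step 9
Reactants: 16 5-(hydroxymethyl)-3-methoxy-2-{[(1S,4aS,8aS)-5,5,8a-trimethyl-2-methylidenedecahydronaphthalen-1-yl]methyl}cyclohexa-2,5-diene-1,4-dione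
Product: 17 tauranin, 3-hydroxy-5-(hydroxymethyl)-2-{[(1S,4aS,8aS)-5,5,8a-trimethyl-2-methylidenedecahydronaphthalen-1-yl]methyl}cyclohexa-2,5-diene-1,4-dione
Conditions: 1 M NaOH, THF/H2O, 0 °C → rt; then 1 M HCl to pH 3
Reagents that add atoms: sodium hydroxide, [Na+].[OH-]
Why: Vinylogous ester saponification (hydroxide addition–elimination at the methoxy-bearing carbon) gives the stabilised hydroxyquinone anion, and acidification releases tauranin without touching any stereocentre.

## Compound list

1 | geranyl bromide, (2E)-1-bromo-3,7-dimethylocta-2,6-diene | CC(C)=CCC/C(C)=C/CBr | starting material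
2 | tert-butyl acetoacetate | CC(=O)CC(=O)OC(C)(C)C | starting material
3 | tert-butyl (6E)-7,11-dimethyl-3-oxododeca-6,10-dienoate | CC(C)=CCC/C(C)=C/CCC(=O)CC(=O)OC(C)(C)C | intermediate
4 | tert-butyl (2E,6E)-7,11-dimethyl-3-(trifluoromethanesulfonyloxy)dodeca-2,6,10-trienoate | CC(C)=CCC/C(C)=C/CC\C(OS(=O)(=O)C(F)(F)F)=C/C(=O)OC(C)(C)C | intermediate
5 | vinylboronic acid pinacol ester | C=CB1OC(C)(C)C(C)(C)O1 | starting material
6 | tert-butyl (2E,6E)-3-ethenyl-7,11-dimethyldodeca-2,6,10-trienoate | CC(C)=CCC/C(C)=C/CC\C(C=C)=C/C(=O)OC(C)(C)C | intermediate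
7 | 2,3,5-trimethoxybenzaldehyde | O=Cc1cc(OC)cc(OC)c1OC | starting material
8 | 1-(dimethoxymethyl)-2,3,5-trimethoxybenzene | COC(OC)c1cc(OC)cc(OC)c1OC | intermediate
9 | [4-(dimethoxymethyl)-2,3,6-trimethoxyphenyl]lithium | [Li]c1c(OC)cc(C(OC)OC)c(OC)c1OC | intermediate (not isolated)
10 | bromo[4-(dimethoxymethyl)-2,3,6-trimethoxyphenyl]magnesium | Br[Mg]c1c(OC)cc(C(OC)OC)c(OC)c1OC | intermediate (not isolated)
11 | tert-butyl (3Z)-5-[4-(dimethoxymethyl)-2,3,6-trimethoxyphenyl]-3-[(3E)-4,8-dimethylnona-3,7-dien-1-yl]pent-3-enoate | CC(C)=CCC/C(C)=C/CC/C(CC(=O)OC(C)(C)C)=C/Cc1c(OC)cc(C(OC)OC)c(OC)c1OC | intermediate (not isolated)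
12 | tert-butyl (3Z)-3-[(3E)-4,8-dimethylnona-3,7-dien-1-yl]-5-(4-formyl-2,3,6-trimethoxyphenyl)pent-3-enoate | CC(C)=CCC/C(C)=C/CC/C(CC(=O)OC(C)(C)C)=C/Cc1c(OC)cc(C=O)c(OC)c1OC | intermediate
13 | spiro-β-lactone: oxetan-2-one spiro-fused at C8 of the trans-decalin (ring O on the α-face of C8, lactone CH2 = C12), 9β-CH2Ar with Ar = 4-formyl-2,3,6-trimethoxyphenyl; (5S,8S,9R,10S) in drimane numbering | O=C1C[C@@]2(O1)CC[C@H]3C(C)(C)CCC[C@]3(C)[C@H]2Cc4c(OC)cc(C=O)c(OC)c4OC | intermediate (not isolated)
14 | 2,3,5-trimethoxy-4-{[(1S,4aS,8aS)-5,5,8a-trimethyl-2-methylidenedecahydronaphthalen-1-yl]methyl}benzaldehyde | C=C1CC[C@H]2C(C)(C)CCC[C@]2(C)[C@H]1Cc1c(OC)cc(C=O)c(OC)c1OC | intermediate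
15 | [2,3,5-trimethoxy-4-{[(1S,4aS,8aS)-5,5,8a-trimethyl-2-methylidenedecahydronaphthalen-1-yl]methyl}phenyl]methanol | C=C1CC[C@H]2C(C)(C)CCC[C@]2(C)[C@H]1Cc1c(OC)cc(CO)c(OC)c1OC | intermediate
16 | 5-(hydroxymethyl)-3-methoxy-2-{[(1S,4aS,8aS)-5,5,8a-trimethyl-2-methylidenedecahydronaphthalen-1-yl]methyl}cyclohexa-2,5-diene-1,4-dione | C=C1CC[C@H]2C(C)(C)CCC[C@]2(C)[C@H]1CC1=C(OC)C(=O)C(CO)=CC1=O | intermediate
17 | tauranin, 3-hydroxy-5-(hydroxymethyl)-2-{[(1S,4aS,8aS)-5,5,8a-trimethyl-2-methylidenedecahydronaphthalen-1-yl]methyl}cyclohexa-2,5-diene-1,4-dione | C=C1CC[C@H]2C(C)(C)CCC[C@]2(C)[C@H]1CC1=C(O)C(=O)C(CO)=CC1=O | target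

## Step count and risks

Total steps: 9. Longest linear sequence: 8 (steps 1, 2, 3, 5, 6, 7, 8, 9 from geranyl bromide).

Steps most likely to fail:

1. Step 6 (the proposed new cyclisation). Risks: proton loss from the C8 cation to endocyclic or conjugated olefins instead of 4-exo carboxyl capture, protodecarboxylation by protonation of the 8,9-alkene, acid isomerisation of the exo-methylene, interference by the aldehyde, or low ee. The fallback uses known chemistry; it sets out from acetal 8 and comes back at 14. Aryllithium 9 (from 8 and n-BuLi as in step 5) is alkylated with commercial (2E,6E)-farnesyl bromide (THF, −78 → 0 °C) to give the farnesylarene acetal F1. Shi epoxidation (L-fructose-derived ketone catalyst, Oxone, pH 10.5 buffer, MeCN/DMM, 0 °C, stopped at partial conversion; internal epoxides removed and F1 recycled) gives the terminal (S)-epoxide F2, which now carries the asymmetric information from an organocatalytic step. Stoichiometric Cp2TiCl (from Cp2TiCl2/Mn, THF, rt) opens the epoxide to the tertiary radical, which bicyclises through the same chair–chair array and terminates by β-hydride loss to the exocyclic alkene, giving the 3β-hydroxy bicycle F3. Barton–McCombie deoxygenation follows: NaH, CS2, MeI give the xanthate F4; Bu3SnH, AIBN, PhMe, 80 °C give the deoxy acetal F5; 1 M HCl/THF then releases 14.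

2. Step 5 (1,6-arylation). Risks: lithiation at C6 instead of C4, sluggish transfer of the di-ortho-substituted aryl group, or erosion of the 3Z geometry. The fallback sets out from 8 (via aryllithium 9) and dienoate 6 and comes back at 12. Quenching 9 with B(OMe)3 and working up with dilute HCl gives the arylboronic acid F6 with the aldehyde already unmasked. Iridium(I)-catalysed 1,6-addition of this boron reagent to 6 ([IrCl(cod)]2, K2CO3, toluene/H2O, 80 °C) then gives 12 directly. This replaces the hard aryl–magnesium/iron manifold by boron-to-iridium transmetalation and aryl–iridium insertion into the s-cis-bound diene, and removes the need for acetal protection during the C–C bond formation.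

3. Step 9 (unmasking the hydroxyquinone). Risks: base-induced decomposition of the hydroxymethylquinone or hydroxide addition at the free ring position. The fallback sets out from 16 and comes back at 17 without any new compound. Instead of breaking the ring C–O bond by hydroxide addition–elimination, the O–CH3 bond is cleaved by chelation-assisted SN2 demethylation (MgI2·OEt2, THF/toluene, 40 °C, then pH 3 buffer), so the quinone never sees aqueous base.

## Further compounds

F1 | step 6 | 1-(dimethoxymethyl)-2,3,5-trimethoxy-4-[(2E,6E)-3,7,11-trimethyldodeca-2,6,10-trien-1-yl]benzene | CC(C)=CCC/C(C)=C/CC/C(C)=C/Cc1c(OC)cc(C(OC)OC)c(OC)c1OC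
F2 | step 6 | (3S)-3-{(3E,7E)-9-[4-(dimethoxymethyl)-2,3,6-trimethoxyphenyl]-3,7-dimethylnona-3,7-dien-1-yl}-2,2-dimethyloxirane | CC1(C)O[C@H]1CC/C(C)=C/CC/C(C)=C/Cc2c(OC)cc(C(OC)OC)c(OC)c2OC
F3 | step 6 | 11-[4-(dimethoxymethyl)-2,3,6-trimethoxyphenyl]drim-8(12)-en-3β-ol (3S; ring fusion and C9 as in 14) | C=C1CC[C@H]2C(C)(C)[C@@H](O)CC[C@]2(C)[C@H]1Cc1c(OC)cc(C(OC)OC)c(OC)c1OC
F4 | step 6 | O-{11-[4-(dimethoxymethyl)-2,3,6-trimethoxyphenyl]drim-8(12)-en-3β-yl} S-methyl carbonodithioate | C=C1CC[C@H]2C(C)(C)[C@@H](OC(=S)SC)CC[C@]2(C)[C@H]1Cc1c(OC)cc(C(OC)OC)c(OC)c1OC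
F5 | step 6 | 11-[4-(dimethoxymethyl)-2,3,6-trimethoxyphenyl]drim-8(12)-ene (dimethyl acetal of 14) | C=C1CC[C@H]2C(C)(C)CCC[C@]2(C)[C@H]1Cc1c(OC)cc(C(OC)OC)c(OC)c1OC
F6 | step 5 | (4-formyl-2,3,6-trimethoxyphenyl)boronic acid | O=Cc1cc(OC)c(B(O)O)c(OC)c1OC
F0 | step 9 | none | none
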